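The earlier runs and the new flask were computed for an exercise; the scatter is artificial.

A small charge of reagent set against a larger one is the comparison that opens this flask, so the runs come first.

| flask | starting material | reagent | time |
|---|---|---|---|
| maple | 0.400 M | 1.00 M |  |
| birch | 0.400 M | 0.500 M |  |
| alder | 1.20 M | 1.00 M |  |
| larch | 0.800 M | 3.00 M | 40 min |

| run | time / min | [target] / M |
|---|---|---|
| maple run | 6.7 | 0.027 |
| maple run | 13 | 0.055 |
| maple run | 20 | 0.078 |
| maple run | 27 | 0.092 |
| maple run | 33 | 0.097 |
| maple run | 40 | 0.109 |
| birch run | 6.7 | 0.014 |
| birch run | 13 | 0.039 |
| birch run | 20 | 0.068 |
| birch run | 27 | 0.079 |
| birch run | 33 | 0.092 |
| birch run | 40 | 0.100 |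
| alder run | 6.7 | 0.056 |
| alder run | 13 | 0.132 |
| alder run | 20 | 0.206 |
| alder run | 27 | 0.261 |
| alder run | 33 | 0.301 |
| alder run | 40 | 0.328 |

(readings scatter by 0.003 M)

* reaction order in [reagent] at the outset, round the charge of the maple run, defined at two percent of the starting material turned into target
* reaction order in [starting material] at the outset, round the charge of the maple run, defined at two percent of the starting material turned into target (one fixed amount of target, the same in the runs compared)
* target in the larch run at 40 min, as a share of the starting material charged

- Overall: starting material + reagent -> target.
- Constant volume, constant temperature.
- A reading of a species includes what of it is bound.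
- "The second partner" is reagent.
- An order is taken over about fifteen percent of the charge, up and down.

Does more reagent keep paying as time passes? At 6.7 min the birch run, with half the [reagent] of the maple run, holds about half of the maple run's target, but at 40 min it holds 0.917 of it. The reckoning made here reads this shrinking gain as target lost in a step with reagent, a step that the overall equation does not show.

How fast is that loss? The slope of the maple run falls from 0.00383 M/min early to 0.00131 M/min late. Counting that whole fall as loss, against the mean late target, gives 39.8 min: this is the loss time, target on hand divided by the rate of its loss. The slope of the birch run goes from 0.00406 M/min early to 0.00162 M/min late, which reads 36.6 min, where loss in step with [reagent] would give 79.5 min, so tying the loss to reagent is a bet and not a reading.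

What does the larch run then hold? Its reagent stands in excess, so the loss is taken as pseudo-first-order in target, and its loss time becomes 13.3 min, shorter than the 40 min asked. From 6.7 min to 20 min the slopes read 0.00406 M/min in the birch run and 0.00383 M/min in the maple run, yet the first reading of the birch run stood at half of that of the maple run, so scaling making with starting material alone, to 0.00767 M/min, is a bet of this reckoning. Making and loss then balance at 12.7% of the charge.

The forecast says 0.2, 0.8 and 28%, on the ground that “All runs slow by time at a similar fractional conversion”. Its yield is what the same share as the maple run gives, and it stands above the reckoning here.

The flask gives 0.29, 0.63 and 13.0%.

    starting material + reagent → intermediate (0.05394 /M/min)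
    intermediate → target (0.2388 /min)
    starting material + reagent ⇌ idle substrate-reagent adduct, settled at all times (1.420 /M)
    target + reagent → side product (0.05046 /M/min)

In the larch run, starting material and reagent fed intermediate and then target, while target and reagent went on to side product from the first target onward. With [reagent] taken at its charge, the step to side product gives the larch run a loss time of 6.61 min, shorter than the 13.3 min estimated from the readings, and at 40 min target stands at 13.0% of the starting material charged.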